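Two numbers and one choice are asked of this flask:

* target at 25 s, in percent of the substrate charged
* the change that raises the amount of target at 25 s, in percent of the substrate charged most ("none" if none brings more than 2 percentage points) (Tuesday's / Sunday's / none)
* amount of target at 25 s, in percent of the substrate charged, after Tuesday's

substrate 0.20 M; gas phase 19 mM (held); time 25 s

    gas phase ⇌ dissolved gas, rate k1*(csat - [dissolved gas]) (k1 = 1.7 s⁻¹, csat = 19 mM)
    target ⇌ isomer of the product (K2 = 1.7, k2 = 0.015 s⁻¹)
    substrate + dissolved gas ⇌ target (K3 = 96 M⁻¹, k3 = 3.2 M⁻¹ s⁻¹)
    dissolved gas + target → over-reacted product (k4 = 4.8 M⁻¹ s⁻¹)
    2 substrate → self-condensation product (k5 = 0.065 M⁻¹ s⁻¹)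

- percent here means substrate units held: one self-condensation product counts as two
- a doubled species enters its step squared and goes two at a time
- at the start none of the gas is dissolved
- run time (flask): 25 s

I keep the books in substrate, the limiting reagent, since transfer could deliver 404% of the charge by 25 s, far more than the charge. Transfer at 1.7 s⁻¹ also outruns uptake at 0.640 s⁻¹, reckoned with substrate as charged, so I book the dissolved gas at saturation, 19 mM. That is somewhat high.

I follow one molecule through its forks.

Substrate to target: a = 0.0608 s⁻¹

Substrate to self-condensation product, at the start: 0.0260 s⁻¹, a share of 30.0% that I leave out of the reckoning.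

Target lost to over-reaction, the way back and the isomer: c = 0.140 s⁻¹, of which over-reaction takes 65.4%.

So, with substrate falling at a and nothing counted as returning from the way back or the isomer, d[target]/dt = a[substrate] − c[target], and in this reckoning target rises while target over substrate stands below the crossover ratio X = a/c = 0.436, and falls above it.

Solved for the charge, target/charge = a/(c − a)·(e^(−at) − e^(−ct)).

At 25 s my books close with 21.9% as substrate, 14.5% as target and 63.6% booked as lost from target, with over-reaction, the way back and the isomer in one entry.

Tuesday's change doubles the gas in both a and the over-reaction term, which gives 4.98%. Sunday's leaves 19 mM unchanged, so it moves nothing in this ledger, and my choice is none.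

The forecast gives 15% (from 13.5% to 16.5%), none, and 13% (from 10.5% to 15.5%), a first figure a little above mine and a second well above it, holding that more gas “mostly moves the peak earlier and speeds the over-reaction”.

The flask gives 15.6% and 9.01%, and the choice is none, with Tuesday's at −6.6 percentage points and Sunday's at −0.52 points. At 25.0 s this flask is not at rest: target over substrate reads 0.549, above X, and target is made at 0.685 of the rate at which it is used up, each step taken net. The neighbour flask read at 40 s also stands above X, at 0.615, with target down to 9.59%. Left ten times as long, this flask holds substrate 0.144%, target 0.227% and self-condensation product 24.4%, while over-reacted product climbs from 28.8% to 72.8%.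

(Its constants are made up; the flask was simulated.)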